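I had no rate constants for these flasks, so I worked from the two earlier runs, in logarithms of the charge.

| setting | teal | violet | flask |
|---|---|---|---|
| electrophile | 46 mM | 73 mM | 33 mM |
| nucleophile | 1.05 equiv | 1.05 equiv | 1.05 equiv |
| remark | run made earlier | run made earlier |  |
| time |  |  | 15 min |

| run | time / min | electrophile / % | product / % |
|---|---|---|---|
| teal | 3.00 | 66.4 | 33.9 |
| teal | 6.00 | 61.4 | 38.0 |
| teal | 10.0 | 58.5 | 41.3 |
| teal | 12.0 | 57.8 | 41.9 |
| teal | 15.0 | 56.2 | 43.7 |
| teal | 20.0 | 55.5 | 45.2 |
| violet | 1.33 | 69.4 | 30.1 |
| violet | 4.00 | 62.3 | 38.0 |
| violet | 6.00 | 59.7 | 39.4 |
| violet | 10.0 | 58.1 | 42.2 |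
| violet | 15.0 | 55.4 | 44.2 |
| violet | 20.0 | 54.5 | 45.9 |

(scatter of a reading: 0.3 percentage points)

- part of the electrophile that has reacted at 15 min
- share of free nucleophile in free nucleophile and protonated nucleophile together, at 15 min

- the numbers in the tables scatter by 0.3 percentage points (one standard deviation)
- a reading or a percentage of product counts all its forms, free or not
- the earlier runs do not show how much of nucleophile is bound; that part of a forecast is a guess

At 15 min, teal had converted 43.8% by its electrophile reading and violet 44.6%. Their charges stand 0.201 decade apart, so conversion climbed 4 percentage points per decade of charge. This flask lies 0.144 decade below teal, which put it at 43.2%.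

The weak link was that slope, resting on a difference of 0.8 points between single readings that scatter by 0.3 points. So I reforged it: the product column is a second reading of the same conversion, and the means of the two columns give 43.8% for teal and 44.4% for violet. That yields the decade slope, the conversion gained per decade of charge at fixed equivalents and time, 3.2 points, and for this flask I committed to 43.3%.

The forecast gave 43.2% (42.2% to 44.2%) for the reacted part of the electrophile and 8% (4% to 25%) for the free share of the nucleophile, reasoning that “The late rate then becomes independent of concentration.”

The flask reacted 42.8% of its electrophile, with free nucleophile at 7.59% of free and protonated nucleophile together.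

    nucleophile + product ⇌ idle adduct, settled at all times (K = 1300 /M)
    nucleophile + acid set free ⇌ protonated nucleophile, settled at all times (K = 5000 /M)
    electrophile + nucleophile ⇌ acid set free + product (K = 9.50, k = 0.140 /M/s)

My decade slope had put this flask 0.50 points above that result. A neighbouring flask, charged with 13 mM of electrophile at the same equivalents and time, lies 0.549 decade below teal, so the same slope gives it 42.0%. The neighbour reached 38.6%, lower by 3.4 points. Between this flask and the neighbour, conversion falls 10 points per decade, steeper than the slope read from teal and violet.

Readings and results are calculated with constants of no real substance; the scatter is artificial.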